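The route rests on disconnecting the aryl ether bond O1–C8a of the chroman. Because C8 carries hydrogen and sits between C8a and the oxygen-bearing C7, a C8≡C8a aryne can be generated from a C8a bromide and is polarised so that oxygen adds at C8a. In one operation the key step forms O1–C8a and closes ring B (the dihydropyran ring), while the quaternary (R)-C2 arrives intact from (R)-linalool. Its precursor is the linalool-derived tertiary alcohol carrying a 2-(2-bromo-6-methylphenyl)ethyl arm whose C7 oxygen is a methoxymethyl ether; this acetal directs lithiation, survives every later base and is cleaved only in the last step.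

Key step: step 6

Assumption: commercial (R)-(−)-linalool of high enantiomeric purity is used, so the route sets no stereocentre itself; chroman numbering (O1, C2, C3, C4, C4a, C5–C8, C8a) is applied to all intermediates.

Step 1
Reactants: 1 4-methoxy-2-methylaniline
Product: 2 2-bromo-4-methoxy-6-methylaniline
Conditions: NBS (1.0 equiv), MeCN, 0 °C
Reagents that add atoms: N-bromosuccinimide, O=C1CCC(=O)N1Br
Why: Electrophilic aromatic bromination should be directed by the amino group, the strongest activator, to its only free ortho position, since the para position is occupied by the methoxy group.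

Step 2
Reactants: 2 2-bromo-4-methoxy-6-methylaniline
Product: 4 1-bromo-2-iodo-5-methoxy-3-methylbenzene, via diazonium tosylate 3 (not isolated)
Conditions: p-TsOH·H2O (3 equiv), NaNO2 (2 equiv), KI (2.5 equiv), MeCN–H2O, 10 °C → rt
Reagents that add atoms: potassium iodide, [K+].[I-]
Why: Diazotisation followed by iodo-dediazoniation (a Sandmeyer-type reaction that needs no copper for iodide) should exchange NH2 for iodine at the same carbon, so the Br/I/CH3 pattern is fixed without a regiochemical choice.

Step 3
Reactants: 4 1-bromo-2-iodo-5-methoxy-3-methylbenzene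
Product: 6 3-bromo-4-iodo-5-methylphenol, via aryloxydibromoborane 5 (not isolated)
Conditions: BBr3 (1.5 equiv), CH2Cl2, −78 → 0 °C; then H2O
Reagents that add atoms: none
Why: Lewis-acid cleavage of the aryl methyl ether (BBr3 demethylation) should proceed by bromide attack on the O-methyl group of the borane adduct and leave both carbon–halogen bonds untouched at low temperature.

Step 4
Reactants: 6 3-bromo-4-iodo-5-methylphenol
Product: 7 1-bromo-2-iodo-5-(methoxymethoxy)-3-methylbenzene
Conditions: MOMCl (1.3 equiv), i-Pr2NEt (2 equiv), CH2Cl2, 0 °C → rt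
Reagents that add atoms: chloromethyl methyl ether, COCCl
Why: O-Alkylation of the phenol with chloromethyl methyl ether under amine base (Williamson-type acetal formation) should give the base-stable methoxymethyl ether that later directs lithiation at C8.

Step 5
Reactants: 7 1-bromo-2-iodo-5-(methoxymethoxy)-3-methylbenzene; 8 (R)-linalool
Product: 10 (R)-1-[2-bromo-4-(methoxymethoxy)-6-methylphenyl]-3,7-dimethyloct-6-en-3-ol, via alkyl-9-BBN adduct 9 (not isolated)
Conditions: 9-BBN-H dimer (2.2 equiv B–H), THF, 0 °C → rt; then 7, Pd(dppf)Cl2 [dppf = 1,1′-bis(diphenylphosphino)ferrocene] (5 mol %), aq. K3PO4 (3 M), DMF, 60 °C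
Reagents that add atoms: none
Why: Anti-Markovnikov hydroboration of the monosubstituted vinyl group by the bulky dialkylborane (the trisubstituted alkene reacts far more slowly) followed by B-alkyl Suzuki–Miyaura coupling should join C4 to C4a at the C–I bond, which adds to zerovalent palladium much faster than the C–Br bond, and the carbinol stereocentre is not involved.

Step 6
Reactants: 10 (R)-1-[2-bromo-4-(methoxymethoxy)-6-methylphenyl]-3,7-dimethyloct-6-en-3-ol
Product: 13 (R)-7-(methoxymethoxy)-2,5-dimethyl-2-(4-methylpent-3-en-1-yl)chromane, via aryne lithium alkoxide 11 (not isolated), via 8-lithiochromane 12 (not isolated)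
Conditions: lithium 2,2,6,6-tetramethylpiperidide (3.2 equiv, from 2,2,6,6-tetramethylpiperidine + n-BuLi), THF (0.02 M), −78 → 0 °C; then H2O
Reagents that add atoms: none
Why: The first equivalent of base forms the tertiary lithium alkoxide, a second removes the C8 hydrogen, which is the only one ortho to bromine and is acidified by both Br and the acetal oxygen, and loss of LiBr gives the C8≡C8a aryne 11. The closest known reaction type is the intramolecular capture of base-generated arynes by tethered alkoxides, which delivers chromans and dihydrobenzofurans. Ring B is closed in a 6-exo-dig mode, the alkoxide oxygen adding to C8a and leaving the aryl anion 12 at C8, where the two flanking oxygens stabilise it until the aqueous quench. No stereocentre is formed; C2 keeps the (R) configuration of linalool because its C–O bond is never broken. The step needs aryne formation across C8–C8a only and O-addition at C8a, not C8: bromine has a single ortho hydrogen, the inductively withdrawing C7 oxygen steers the nucleophile to the remote aryne carbon C8a, and the three-carbon tether from C4a can reach only C8a. The hindered, weakly nucleophilic amide and high dilution should keep intermolecular additions to the aryne in check.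

Step 7
Reactants: 13 (R)-7-(methoxymethoxy)-2,5-dimethyl-2-(4-methylpent-3-en-1-yl)chromane
Product: 15 (E)-5-[(R)-7-(methoxymethoxy)-2,5-dimethylchroman-2-yl]-2-methylpent-2-en-1-ol, via enal 14 (not isolated)
Conditions: SeO2 (0.5 equiv), t-BuOOH (3 equiv), CH2Cl2, 0 °C → rt; then NaBH4, MeOH, 0 °C
Reagents that add atoms: tert-butyl hydroperoxide, CC(C)(C)OO
Why: Sharpless-type SeO2-catalysed allylic oxidation (ene reaction, then [2,3]-sigmatropic shift) should hydroxylate the (E)-methyl group of the trisubstituted alkene selectively, and the reductive work-up should return any over-oxidised enal 14 to the alcohol.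

Step 8
Reactants: 15 (E)-5-[(R)-7-(methoxymethoxy)-2,5-dimethylchroman-2-yl]-2-methylpent-2-en-1-ol
Product: 16 (R)-2-[(E)-5-bromo-4-methylpent-3-en-1-yl]-7-(methoxymethoxy)-2,5-dimethylchromane
Conditions: CBr4 (1.3 equiv), PPh3 (1.4 equiv), CH2Cl2, 0 °C
Reagents that add atoms: carbon tetrabromide, BrC(Br)(Br)Br
Why: The Appel reaction should convert the primary allylic alcohol into the bromide by SN2 displacement of the oxyphosphonium group under neutral conditions that spare the acetal and the alkene geometry.

Step 9
Reactants: 16 (R)-2-[(E)-5-bromo-4-methylpent-3-en-1-yl]-7-(methoxymethoxy)-2,5-dimethylchromane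
Product: 17 (E)-7-[(R)-7-(methoxymethoxy)-2,5-dimethylchroman-2-yl]-4-methylhept-4-enenitrile
Conditions: MeCN (5 equiv), n-BuLi (5 equiv), THF, −78 °C; then 16, −78 → −40 °C
Reagents that add atoms: acetonitrile, CC#N
Why: SN2 alkylation of lithioacetonitrile by the primary allylic bromide (excess nucleophile to suppress double alkylation) should add the two-carbon unit needed between the two alkenes of the side chain with retention of the (E)-alkene.

Step 10
Reactants: 17 (E)-7-[(R)-7-(methoxymethoxy)-2,5-dimethylchroman-2-yl]-4-methylhept-4-enenitrile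
Product: 19 (E)-7-[(R)-7-(methoxymethoxy)-2,5-dimethylchroman-2-yl]-4-methylhept-4-enal, via N-aluminio aldimine 18 (not isolated)
Conditions: i-Bu2AlH (1.3 equiv), CH2Cl2, −78 °C; then 10% aq. tartaric acid, 0 °C → rt
Reagents that add atoms: water, O
Why: i-Bu2AlH should add once to the nitrile to give a stable N-aluminio aldimine that is hydrolysed to the aldehyde on mild acidic work-up (partial reduction of a nitrile), without over-reduction.

Step 11
Reactants: 19 (E)-7-[(R)-7-(methoxymethoxy)-2,5-dimethylchroman-2-yl]-4-methylhept-4-enal; 20 methyl 2-[bis(2,2,2-trifluoroethoxy)phosphoryl]propanoate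
Product: 21 methyl (2Z,6E)-9-[(R)-7-(methoxymethoxy)-2,5-dimethylchroman-2-yl]-2,6-dimethylnona-2,6-dienoate
Conditions: 20 (1.2 equiv), KN(SiMe3)2 (1.15 equiv), 18-crown-6 (5 equiv), THF, −78 °C; then 19
Reagents that add atoms: none
Why: The Still–Gennari modification of the Horner–Wadsworth–Emmons reaction, with the electron-poor bis(trifluoroethyl) phosphonate and a dissociated potassium enolate, should eliminate fast from the kinetically formed adduct and so give the (Z)-configured trisubstituted enoate.

Step 12
Reactants: 21 methyl (2Z,6E)-9-[(R)-7-(methoxymethoxy)-2,5-dimethylchroman-2-yl]-2,6-dimethylnona-2,6-dienoate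
Product: 22 methyl (2Z,6E)-9-[(R)-7-hydroxy-2,5-dimethylchroman-2-yl]-2,6-dimethylnona-2,6-dienoate
Conditions: HCl (0.5 M), MeOH, rt
Reagents that add atoms: none
Why: Acid-catalysed cleavage of the aryl methoxymethyl acetal in methanol (transacetalisation to dimethoxymethane) should free the C7 phenol under conditions too mild to affect the methyl ester, either alkene or the chroman ether.

Compound list

1 | 4-methoxy-2-methylaniline | COc1ccc(N)c(C)c1 | starting material
2 | 2-bromo-4-methoxy-6-methylaniline | COc1cc(C)c(N)c(Br)c1 | intermediate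
3 | 2-bromo-4-methoxy-6-methylbenzenediazonium p-toluenesulfonate (not isolated) | COc1cc(C)c([N+]#N)c(Br)c1.Cc1ccc(cc1)S(=O)(=O)[O-] | intermediate
4 | 1-bromo-2-iodo-5-methoxy-3-methylbenzene | COc1cc(C)c(I)c(Br)c1 | intermediate
5 | dibromo(3-bromo-4-iodo-5-methylphenoxy)borane (not isolated) | BrB(Br)Oc1cc(C)c(I)c(Br)c1 | intermediate
6 | 3-bromo-4-iodo-5-methylphenol | Oc1cc(C)c(I)c(Br)c1 | intermediate
7 | 1-bromo-2-iodo-5-(methoxymethoxy)-3-methylbenzene | COCOc1cc(C)c(I)c(Br)c1 | intermediate
8 | (R)-linalool, (3R)-3,7-dimethylocta-1,6-dien-3-ol | CC(C)=CCC[C@](O)(C)C=C | starting material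
9 | (S)-1-(9-borabicyclo[3.3.1]nonan-9-yl)-3,7-dimethyloct-6-en-3-ol (same spatial arrangement as 8; descriptor changes by priority only; not isolated) | CC(C)=CCC[C@](O)(C)CCB1C2CCCC1CCC2 | intermediate
10 | (R)-1-[2-bromo-4-(methoxymethoxy)-6-methylphenyl]-3,7-dimethyloct-6-en-3-ol | CC(C)=CCC[C@](O)(C)CCc1c(C)cc(OCOC)cc1Br | intermediate
11 | lithium (R)-1-[4-(methoxymethoxy)-6-methyl-2,3-didehydrophenyl]-3,7-dimethyloct-6-en-3-olate, the C8≡C8a aryne (not isolated) | [Li+].CC(C)=CCC[C@]([O-])(C)CCC1=C(C)C=C(OCOC)C#C1 | intermediate
12 | (R)-8-lithio-7-(methoxymethoxy)-2,5-dimethyl-2-(4-methylpent-3-en-1-yl)chromane (not isolated) | CC(C)=CCC[C@]1(C)CCc2c(C)cc(OCOC)c([Li])c2O1 | intermediate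
13 | (R)-7-(methoxymethoxy)-2,5-dimethyl-2-(4-methylpent-3-en-1-yl)chromane | CC(C)=CCC[C@]1(C)CCc2c(C)cc(OCOC)cc2O1 | intermediate
14 | (E)-5-[(R)-7-(methoxymethoxy)-2,5-dimethylchroman-2-yl]-2-methylpent-2-enal (not isolated) | O=C/C(C)=C/CC[C@]1(C)CCc2c(C)cc(OCOC)cc2O1 | intermediate
15 | (E)-5-[(R)-7-(methoxymethoxy)-2,5-dimethylchroman-2-yl]-2-methylpent-2-en-1-ol | OC/C(C)=C/CC[C@]1(C)CCc2c(C)cc(OCOC)cc2O1 | intermediate
16 | (R)-2-[(E)-5-bromo-4-methylpent-3-en-1-yl]-7-(methoxymethoxy)-2,5-dimethylchromane | BrC/C(C)=C/CC[C@]1(C)CCc2c(C)cc(OCOC)cc2O1 | intermediate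
17 | (E)-7-[(R)-7-(methoxymethoxy)-2,5-dimethylchroman-2-yl]-4-methylhept-4-enenitrile | N#CCC/C(C)=C/CC[C@]1(C)CCc2c(C)cc(OCOC)cc2O1 | intermediate
18 | N-(diisobutylaluminio) aldimine of aldehyde 19 (not isolated) | CC(C)C[Al](CC(C)C)N=CCC/C(C)=C/CC[C@]1(C)CCc2c(C)cc(OCOC)cc2O1 | intermediate
19 | (E)-7-[(R)-7-(methoxymethoxy)-2,5-dimethylchroman-2-yl]-4-methylhept-4-enal | O=CCC/C(C)=C/CC[C@]1(C)CCc2c(C)cc(OCOC)cc2O1 | intermediate
20 | methyl 2-[bis(2,2,2-trifluoroethoxy)phosphoryl]propanoate | COC(=O)C(C)P(=O)(OCC(F)(F)F)OCC(F)(F)F | starting material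
21 | methyl (2Z,6E)-9-[(R)-7-(methoxymethoxy)-2,5-dimethylchroman-2-yl]-2,6-dimethylnona-2,6-dienoate | COC(=O)/C(C)=C\CC/C(C)=C/CC[C@]1(C)CCc2c(C)cc(OCOC)cc2O1 | intermediate
22 | methyl (2Z,6E)-9-[(R)-7-hydroxy-2,5-dimethylchroman-2-yl]-2,6-dimethylnona-2,6-dienoate (CNP0319148.1) | COC(=O)/C(C)=C\CC/C(C)=C/CC[C@]1(C)CCc2c(C)cc(O)cc2O1 | target

Total step count: 12. Longest linear sequence: 12 steps (1 → 22); the linalool branch (8 → 22) runs over 8 steps.

The three steps most likely to fail are steps 6, 5 and 7.

For step 6, the aryne could be intercepted intermolecularly by the amide base or by a second alkoxide before ring closure. Bromine could also migrate between aryllithiums before LiBr is lost. As a fallback, the same O1–C8a bond would be made from 10 by palladium-catalysed intramolecular C–O coupling (Pd(OAc)2, 1,1′-bis(diphenylphosphino)ferrocene, Cs2CO3, toluene, 90 °C). This cyclisation is known for tertiary alcohols, whose palladium alkoxides cannot undergo β-hydride elimination. It gives 13 directly and forms no new compound.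

For step 5, oxidative addition and transmetalation at the doubly ortho-substituted C–I bond may be slow. Protodeboronation, β-hydride elimination of the alkylpalladium species or insertion into the C–Br bond could then compete. As a fallback, 7 and 8 would be joined by a Mizoroki–Heck reaction at the vinyl group (Pd(OAc)2, n-Bu4NCl, NaHCO3, DMF, 80 °C), which should give (R,E)-1-[2-bromo-4-(methoxymethoxy)-6-methylphenyl]-3,7-dimethylocta-1,6-dien-3-ol F1. Its disubstituted styrenyl alkene would then be reduced with diimide (2-nitrobenzenesulfonyl hydrazide, Et3N, CH2Cl2, rt), which should spare the trisubstituted alkene and the C–Br bond. This rejoins the route at 10.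

For step 7, conversion may stall, the allylic alcohol may be oxidised further, and the electron-rich ring or its benzylic positions may be attacked. As a fallback, Lemieux–Johnson cleavage of the trisubstituted alkene of 13 (OsO4 cat., NaIO4, 2,6-lutidine, dioxane–H2O) would give (S)-3-[7-(methoxymethoxy)-2,5-dimethylchroman-2-yl]propanal F2 (same spatial arrangement; descriptor changes by priority only). Wittig olefination with Ph3P=C(CH3)CO2Et (CH2Cl2, rt → 40 °C) should then give ethyl (E)-5-[(R)-7-(methoxymethoxy)-2,5-dimethylchroman-2-yl]-2-methylpent-2-enoate F3. Reduction with i-Bu2AlH (CH2Cl2, −78 °C) would deliver the allylic alcohol 15, where the route is rejoined.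

Further compounds

F0 | step 6 | none | none
F1 | step 5 | (R,E)-1-[2-bromo-4-(methoxymethoxy)-6-methylphenyl]-3,7-dimethylocta-1,6-dien-3-ol | CC(C)=CCC[C@](O)(C)/C=C/c1c(C)cc(OCOC)cc1Br
F2 | step 7 | (S)-3-[7-(methoxymethoxy)-2,5-dimethylchroman-2-yl]propanal | O=CCC[C@]1(C)CCc2c(C)cc(OCOC)cc2O1
F3 | step 7 | ethyl (E)-5-[(R)-7-(methoxymethoxy)-2,5-dimethylchroman-2-yl]-2-methylpent-2-enoate | CCOC(=O)/C(C)=C/CC[C@]1(C)CCc2c(C)cc(OCOC)cc2O1
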